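**Strategy.** Ring B, with the C8 methyl para to the gem-dimethyl carbon C4 on C5, is the p-menthane skeleton of (R)-carvone, whose isopropenyl carbon becomes C4. Everything rests on building ring A from a two-carbon unit: an iron-hydride-initiated radical–polar crossover annulation in which the tertiary C4 radical adds to acrolein (C3–C4) and the resulting enolate closes on a formyl group at C10 (C1–C2), so the trans-decalin and its C4 quaternary centre arise in one operation. The precursor is 6-formyl-6-methylcarvone. The leftover C1 hydroxyl and C2 formyl groups are excised, and ring B is finished by stereoinvertive allylic hydrogenolysis at C9 and a Woodward cis-hydroxylation.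

Key step: step 4

Assumption: labdane numbering (C1–C20, α/β faces, C10 methyl β) is used for all compounds, including the monocyclic ones; compounds 1, 5 and 10 are taken as commercial.

**Step 1**
Reactants: 1 (R)-(−)-carvone
Product: 2 (5R,6S)-2,6-dimethyl-5-(prop-1-en-2-yl)cyclohex-2-en-1-one (trans-6-methylcarvone; any cis epimer is carried along)
Conditions: LiN(i-Pr)2, THF, −78 °C; MeI, −78 → 0 °C
Reagents that add atoms: iodomethane CI
Why: Kinetic α′-deprotonation gives the cross-conjugated lithium enolate, whose alkylation (enolate C-methylation) occurs mainly anti to the isopropenyl group; the new centre is planarised again in step 2, so its configuration does not matter.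

**Step 2**
Reactants: 2 (5R,6S)-2,6-dimethyl-5-(prop-1-en-2-yl)cyclohex-2-en-1-one
Product: 3 (5S,6R)-6-(hydroxymethyl)-2,6-dimethyl-5-(prop-1-en-2-yl)cyclohex-2-en-1-one
Conditions: LiN(i-Pr)2, THF, −78 → −20 °C; CH2O gas (cracked paraformaldehyde), −78 °C; NH4Cl aq.
Reagents that add atoms: formaldehyde C=O
Why: Aldol addition of the tetrasubstituted enolate to formaldehyde takes place on the face anti to the neighbouring isopropenyl group, which sets C10 with the methyl cis and the CH2OH (future C1) trans to the isopropenyl group.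

**Step 3**
Reactants: 3 (5S,6R)-6-(hydroxymethyl)-2,6-dimethyl-5-(prop-1-en-2-yl)cyclohex-2-en-1-one
Product: 4 (1R,6S)-1,3-dimethyl-2-oxo-6-(prop-1-en-2-yl)cyclohex-3-ene-1-carbaldehyde
Conditions: Dess–Martin periodinane, CH2Cl2, 0 °C → rt
Reagents that add atoms: none
Why: Dess–Martin oxidation of the neopentyl primary alcohol stops at the aldehyde under non-basic conditions, so the non-enolisable β-keto aldehyde is not exposed to retro-Claisen cleavage and no stereocentre is touched.

**Step 4**
Reactants: 4 (1R,6S)-1,3-dimethyl-2-oxo-6-(prop-1-en-2-yl)cyclohex-3-ene-1-carbaldehyde; 5 acrolein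
Product: 6 (4aS,8aR)-1-hydroxy-4,4,7,8a-tetramethyl-8-oxo-1,2,3,4,4a,5,8,8a-octahydronaphthalene-2-carbaldehyde (mixture of C1/C2 epimers)
Conditions: Fe(acac)3 (0.5 equiv), PhSiH3, 5 (3 equiv), EtOH/(CH2OH)2, 0 °C → rt
Reagents that add atoms: none
Why: The iron hydride formed from Fe(acac)3 and PhSiH3 transfers a hydrogen atom to the CH2 terminus of the isopropenyl group, the tertiary C4 radical adds to the β-carbon of acrolein (C3–C4, Giese addition), the α-formyl radical at C2 is reduced by divalent iron to an iron enolate, and this enolate adds to the C1 formyl group (C1–C2, aldol) before ethanol protonates the aldolate. The closest known reaction type is the hydrogen-atom-transfer-initiated radical–polar crossover annulation of an alkene that carries a carbonyl group two atoms away with an enal or enone. Ring A is the only ring closed, by a 6-(enolexo)-exo-trig aldol addition after the intermolecular radical step. C5 and C10 are not touched, and because the formyl group on C10 and the side chain on C5 are trans on ring B they can only bridge diequatorially, which gives the trans ring fusion; the new centres C1 and C2 form as a mixture and are erased in steps 5 and 6. The step needs hydrogen atom transfer to the electron-rich 1,1-disubstituted alkene rather than to the electron-poor enone or acrolein double bonds, and aldol closure on the aldehyde rather than on the conjugated C9 ketone; the polarity preference of the metal hydride and the higher electrophilicity of the aldehyde (the ketone would give a bridged ring) secure both. Excess acrolein keeps the intermolecular addition faster than 1,5-abstraction of the formyl hydrogen by the C4 radical.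

**Step 5**
Reactants: 6 (4aS,8aR)-1-hydroxy-4,4,7,8a-tetramethyl-8-oxo-1,2,3,4,4a,5,8,8a-octahydronaphthalene-2-carbaldehyde
Product: 7 (4aS,8aS)-4,4,7,8a-tetramethyl-8-oxo-3,4,4a,5,8,8a-hexahydronaphthalene-2-carbaldehyde
Conditions: MsCl, Et3N, CH2Cl2, 0 °C → rt
Reagents that add atoms: none
Why: Mesylation of the C1 hydroxyl and E1cB elimination through the C2 formyl enolate (aldol-type dehydration) can only give the C1=C2 enal because C10 is quaternary, and this removes both stereocentres created in step 4.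

**Step 6**
Reactants: 7 (4aS,8aS)-4,4,7,8a-tetramethyl-8-oxo-3,4,4a,5,8,8a-hexahydronaphthalene-2-carbaldehyde
Product: 8 (4aS,8aS)-2,5,5,8a-tetramethyl-4a,5,6,8a-tetrahydronaphthalen-1(4H)-one
Conditions: RhCl3·3H2O (5 mol%), 1,3-bis(diphenylphosphino)propane (10 mol%), diglyme, 160 °C
Reagents that add atoms: none
Why: Rhodium-catalysed decarbonylation (Tsuji–Wilkinson type) of the unsaturated aldehyde proceeds by acyl C–H oxidative addition, CO extrusion and C–H reductive elimination, leaving the ring-B enone untouched; any migration of the ring-A double bond is harmless because step 7 saturates it.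

**Step 7**
Reactants: 8 (4aS,8aS)-2,5,5,8a-tetramethyl-4a,5,6,8a-tetrahydronaphthalen-1(4H)-one
Product: 9 (4aS,8aS)-2,5,5,8a-tetramethyl-4a,5,6,7,8,8a-hexahydronaphthalen-1(4H)-one
Conditions: H2 (1 atm), RhCl(PPh3)3 (5 mol%), benzene, rt
Reagents that add atoms: none
Why: Homogeneous hydrogenation with RhCl(PPh3)3 discriminates sterically and electronically, so the cis-disubstituted C1=C2 bond should be reduced while the trisubstituted conjugated C7=C8 bond survives (as in the selective hydrogenation of carvone itself); no stereocentre is formed.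

**Step 8**
Reactants: 9 (4aS,8aS)-2,5,5,8a-tetramethyl-4a,5,6,7,8,8a-hexahydronaphthalen-1(4H)-one; 10 (4-bromobut-1-yn-1-yl)trimethylsilane
Product: 13 methyl (1S,4aS,8aS)-2,5,5,8a-tetramethyl-1-[4-(trimethylsilyl)but-3-yn-1-yl]-1,4,4a,5,6,7,8,8a-octahydronaphthalen-1-yl carbonate (9β-carbonate), via [4-(trimethylsilyl)but-3-yn-1-yl]magnesium bromide 11 (not isolated), via bromomagnesium 9β-alkoxide 12 (not isolated)
Conditions: 10, Mg, THF, rt; LaCl3·2LiCl, 9, THF, 0 °C; ClCO2Me, 0 °C → rt
Reagents that add atoms: methyl chloroformate COC(=O)Cl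
Why: Grignard 1,2-addition to the C9 carbonyl occurs from the α face, anti to the axial C10 methyl, so the oxygen is 9β, and acylation of the magnesium alkoxide in the same flask gives the tertiary allylic carbonate.

**Step 9**
Reactants: 13 methyl (1S,4aS,8aS)-2,5,5,8a-tetramethyl-1-[4-(trimethylsilyl)but-3-yn-1-yl]-1,4,4a,5,6,7,8,8a-octahydronaphthalen-1-yl carbonate
Product: 14 trimethyl{4-[(1S,4aS,8aS)-2,5,5,8a-tetramethyl-1,4,4a,5,6,7,8,8a-octahydronaphthalen-1-yl]but-1-yn-1-yl}silane (14-trimethylsilyl-15,16-dinorlabd-7-en-13-yne, 9α-H)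
Conditions: Pd(OAc)2 (5 mol%), n-Bu3P (20 mol%), HCO2H, Et3N, THF, 40 °C
Reagents that add atoms: none
Why: In this palladium-catalysed formate hydrogenolysis of an allylic carbonate (Tsuji reduction), zerovalent palladium ionises the 9β C–O bond with inversion to an α-face allyl complex and the formate-derived hydride is delivered from palladium to the more substituted terminus C9, which should give 9α-H with the side chain 9β and keep the double bond at C7=C8.

**Step 10**
Reactants: 14 trimethyl{4-[(1S,4aS,8aS)-2,5,5,8a-tetramethyl-1,4,4a,5,6,7,8,8a-octahydronaphthalen-1-yl]but-1-yn-1-yl}silane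
Product: 17 (7β,8β)-15,16-dinorlabd-13-yne-7,8-diol, via 7α-iodo-8β-acetate 15 (not isolated), via 7β-acetoxy-8β-ol 16 (not isolated)
Conditions: N-iodosuccinimide, AcOH, rt; KOAc, AcOH/H2O 95:5, 100 °C; K2CO3, MeOH, 40 °C
Reagents that add atoms: acetic acid CC(=O)O
Why: In this silver-free Woodward cis-hydroxylation, iodonium formation on the open α face and trans-diaxial Markovnikov opening by acetic acid at C8 give the 7α-iodo-8β-acetate, whose acetoxy group displaces iodide with inversion to a cis-fused dioxolanylium ion that water opens to the 7β,8β hydroxy acetate (both oxygens syn to the C10 methyl, the face opposite to an OsO4 dihydroxylation), and methanolysis then removes the acetyl and alkynylsilyl groups.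

**Step 11**
Reactants: 17 (7β,8β)-15,16-dinorlabd-13-yne-7,8-diol
Product: 19 (7β,8β,13E)-labd-13-ene-7,8,15-triol, via alkenyldimethylalane 18 (not isolated)
Conditions: Me3Al (6 equiv), Cp2ZrCl2 (0.5 equiv), CH2Cl2, 0 °C → rt; (CH2O)n, THF, 0 °C → rt; Rochelle salt aq.
Reagents that add atoms: trimethylaluminium C[Al](C)C; formaldehyde C=O
Why: Zirconium-catalysed carboalumination (Negishi) adds methyl and aluminium syn across the terminal alkyne with methyl at the internal carbon C13, and hydroxymethylation of the alkenylalane with retention fixes the 13E geometry, the two hydroxyls being carried as aluminium alkoxides.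

**Step 12**
Reactants: 19 (7β,8β,13E)-labd-13-ene-7,8,15-triol
Product: 20 (7β,8β,13E)-8-hydroxylabd-13-ene-7,15-diyl diacetate
Conditions: Ac2O, pyridine, rt
Reagents that add atoms: acetic anhydride CC(=O)OC(C)=O
Why: Acetylation with acetic anhydride in pyridine esterifies the primary C15 and the equatorial secondary C7 hydroxyl, whereas the axial tertiary C8 hydroxyl should not react without a stronger acyl-transfer catalyst.

**Step 13**
Reactants: 20 (7β,8β,13E)-8-hydroxylabd-13-ene-7,15-diyl diacetate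
Product: 21 (7β,8β,13E)-8,15-dihydroxylabd-13-en-7-yl acetate (target)
Conditions: immobilised Candida antarctica lipase B, n-BuOH, MTBE, 30 °C
Reagents that add atoms: none
Why: Lipase-catalysed alcoholysis should cleave only the unhindered primary allylic acetate, since the secondary 7β-acetate on the decalin next to the tertiary carbinol is a poor enzyme substrate, and the neutral conditions avoid acyl migration.

**Compound list**
1 | (R)-(−)-carvone, (5R)-2-methyl-5-(prop-1-en-2-yl)cyclohex-2-en-1-one | CC1=CC[C@@H](C(C)=C)CC1=O | starting material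
2 | (5R,6S)-2,6-dimethyl-5-(prop-1-en-2-yl)cyclohex-2-en-1-one (trans-6-methylcarvone) | CC1=CC[C@@H](C(C)=C)[C@H](C)C1=O | intermediate
3 | (5S,6R)-6-(hydroxymethyl)-2,6-dimethyl-5-(prop-1-en-2-yl)cyclohex-2-en-1-one | CC1=CC[C@@H](C(C)=C)[C@](C)(CO)C1=O | intermediate
4 | (1R,6S)-1,3-dimethyl-2-oxo-6-(prop-1-en-2-yl)cyclohex-3-ene-1-carbaldehyde | CC1=CC[C@@H](C(C)=C)[C@](C)(C=O)C1=O | intermediate
5 | acrolein (prop-2-enal) | C=CC=O | starting material
6 | (4aS,8aR)-1-hydroxy-4,4,7,8a-tetramethyl-8-oxo-1,2,3,4,4a,5,8,8a-octahydronaphthalene-2-carbaldehyde (C1/C2 epimer mixture) | CC1=CC[C@H]2C(C)(C)CC(C=O)C(O)[C@]2(C)C1=O | intermediate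
7 | (4aS,8aS)-4,4,7,8a-tetramethyl-8-oxo-3,4,4a,5,8,8a-hexahydronaphthalene-2-carbaldehyde | CC1=CC[C@H]2C(C)(C)CC(C=O)=C[C@]2(C)C1=O | intermediate
8 | (4aS,8aS)-2,5,5,8a-tetramethyl-4a,5,6,8a-tetrahydronaphthalen-1(4H)-one | CC1=CC[C@H]2C(C)(C)CC=C[C@]2(C)C1=O | intermediate
9 | (4aS,8aS)-2,5,5,8a-tetramethyl-4a,5,6,7,8,8a-hexahydronaphthalen-1(4H)-one | CC1=CC[C@H]2C(C)(C)CCC[C@]2(C)C1=O | intermediate
10 | (4-bromobut-1-yn-1-yl)trimethylsilane | C[Si](C)(C)C#CCCBr | starting material
11 | [4-(trimethylsilyl)but-3-yn-1-yl]magnesium bromide | C[Si](C)(C)C#CCC[Mg]Br | intermediate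
12 | bromomagnesium (1S,4aS,8aS)-2,5,5,8a-tetramethyl-1-[4-(trimethylsilyl)but-3-yn-1-yl]-1,4,4a,5,6,7,8,8a-octahydronaphthalen-1-olate (9β-O) | CC1=CC[C@H]2C(C)(C)CCC[C@]2(C)[C@]1(O[Mg]Br)CCC#C[Si](C)(C)C | intermediate
13 | methyl (1S,4aS,8aS)-2,5,5,8a-tetramethyl-1-[4-(trimethylsilyl)but-3-yn-1-yl]-1,4,4a,5,6,7,8,8a-octahydronaphthalen-1-yl carbonate (9β-carbonate, side chain 9α) | CC1=CC[C@H]2C(C)(C)CCC[C@]2(C)[C@]1(OC(=O)OC)CCC#C[Si](C)(C)C | intermediate
14 | trimethyl{4-[(1S,4aS,8aS)-2,5,5,8a-tetramethyl-1,4,4a,5,6,7,8,8a-octahydronaphthalen-1-yl]but-1-yn-1-yl}silane (9α-H, side chain 9β) | CC1=CC[C@H]2C(C)(C)CCC[C@]2(C)[C@H]1CCC#C[Si](C)(C)C | intermediate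
15 | (7α,8β)-7-iodo-14-(trimethylsilyl)-15,16-dinorlabd-13-yn-8-yl acetate | I[C@@H]1C[C@H]2C(C)(C)CCC[C@]2(C)[C@@H](CCC#C[Si](C)(C)C)[C@@]1(C)OC(C)=O | intermediate
16 | (7β,8β)-8-hydroxy-14-(trimethylsilyl)-15,16-dinorlabd-13-yn-7-yl acetate (an 8-acetate regioisomer, if formed, converges in the methanolysis) | CC(=O)O[C@H]1C[C@H]2C(C)(C)CCC[C@]2(C)[C@@H](CCC#C[Si](C)(C)C)[C@@]1(C)O | intermediate
17 | (7β,8β)-15,16-dinorlabd-13-yne-7,8-diol | O[C@H]1C[C@H]2C(C)(C)CCC[C@]2(C)[C@@H](CCC#C)[C@@]1(C)O | intermediate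
18 | dimethyl[(13E)-7β,8β-bis(dimethylaluminiooxy)-15-norlabd-13-en-14-yl]alane | C[Al](C)O[C@H]1C[C@H]2C(C)(C)CCC[C@]2(C)[C@@H](CC/C(C)=C/[Al](C)C)[C@@]1(C)O[Al](C)C | intermediate
19 | (7β,8β,13E)-labd-13-ene-7,8,15-triol | O[C@H]1C[C@H]2C(C)(C)CCC[C@]2(C)[C@@H](CC/C(C)=C/CO)[C@@]1(C)O | intermediate
20 | (7β,8β,13E)-8-hydroxylabd-13-ene-7,15-diyl diacetate | CC(=O)O[C@H]1C[C@H]2C(C)(C)CCC[C@]2(C)[C@@H](CC/C(C)=C/COC(C)=O)[C@@]1(C)O | intermediate
21 | (7β,8β,13E)-8,15-dihydroxylabd-13-en-7-yl acetate | CC(=O)O[C@H]1C[C@H]2C(C)(C)CCC[C@]2(C)[C@@H](CC/C(C)=C/CO)[C@@]1(C)O | target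

**Totals.** Total steps: 13. Longest linear sequence: 13 steps (1 → 21).

**Steps most likely to fail**

Step 4. The C4 radical may abstract the formyl hydrogen (1,5-transfer) or be reduced before it meets acrolein, acrolein may polymerise, and the β-keto aldehyde may lose its formyl group. The fallback sets out from 2 and returns at 9, making the two ring-A bonds in separate operations. The enolate of 2 (LiN(i-Pr)2) is alkylated anti to the isopropenyl group with methyl 2-(bromomethyl)acrylate (C1–C2) to give 6-[2-(methoxycarbonyl)allyl]-6-methylcarvone F1. Fe(acac)3/PhSiH3 in EtOH then closes ring A by intramolecular Giese cyclisation of the C4 radical on the acrylate CH2 terminus (C3–C4, 6-endo) to the bicyclic methyl ester F2. LiOH gives the carboxylic acid F3, and an acridinium-photocatalysed hydrodecarboxylation (PhSSPh, i-Pr2NEt, CF3CH2OH, blue light) gives 9.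

Step 9. Ionisation of the hindered, pseudo-equatorial tertiary carbonate may be slow, the allyl complex may undergo β-hydride elimination to dienes, or hydride may be delivered to C7 to give the tetrasubstituted C8=C9 isomer. The fallback sets out from 9 and returns at 14. Addition of 11 to 9 with aqueous quench gives the tertiary allylic alcohol F4. Pyridinium chlorochromate (C5H5NH[CrO3Cl]) effects oxidative 1,3-transposition (Babler–Dauben oxidation) to the 7-oxo-8-ene F5, and NaBH4/CeCl3 (Luche reduction, hydride from the α face) gives the 7β-allylic alcohol F6. A Mitsunobu reaction with 2-nitrobenzenesulfonylhydrazide (PPh3, DEAD, −30 °C → rt) gives with inversion the 7α-sulfonylhydrazine F7, which loses sulfinic acid to the allylic diazene F8. Its retro-ene loss of N2 delivers hydrogen suprafacially to the α face of C9 and gives 14.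

Step 10. The alkynylsilane may undergo iodo-desilylation, the tertiary acetate may eliminate instead of participating, or the iodonium may open with poor regio- or facial control. The fallback sets out from 14 and returns at 17. mCPBA gives the 7α,8α-epoxide F9, and HClO4 in aqueous THF opens it trans-diaxially at C8 to the 7α,8β-diol F10. Dess–Martin oxidation of the secondary hydroxyl gives the 8β-hydroxy-7-ketone F11, and NaBH4 (axial hydride delivery from the α face) gives the silylated 7β,8β-diol F12. K2CO3/MeOH removes the silyl group to give 17.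

**Further compounds**
F1 | step 4 | methyl 2-{[1,3-dimethyl-2-oxo-6-(prop-1-en-2-yl)cyclohex-3-en-1-yl]methyl}prop-2-enoate (acrylate-bearing CH2 trans to the isopropenyl group) | CC1=CC[C@@H](C(C)=C)[C@](C)(CC(=C)C(=O)OC)C1=O
F2 | step 4 | methyl (4aS,8aS)-4,4,7,8a-tetramethyl-8-oxo-1,2,3,4,4a,5,8,8a-octahydronaphthalene-2-carboxylate (C2 epimers) | CC1=CC[C@H]2C(C)(C)CC(C(=O)OC)C[C@]2(C)C1=O
F3 | step 4 | (4aS,8aS)-4,4,7,8a-tetramethyl-8-oxo-1,2,3,4,4a,5,8,8a-octahydronaphthalene-2-carboxylic acid (C2 epimers) | CC1=CC[C@H]2C(C)(C)CC(C(=O)O)C[C@]2(C)C1=O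
F4 | step 9 | (1S,4aS,8aS)-2,5,5,8a-tetramethyl-1-[4-(trimethylsilyl)but-3-yn-1-yl]-1,4,4a,5,6,7,8,8a-octahydronaphthalen-1-ol (9β-OH) | CC1=CC[C@H]2C(C)(C)CCC[C@]2(C)[C@]1(O)CCC#C[Si](C)(C)C
F5 | step 9 | 14-(trimethylsilyl)-15,16-dinorlabd-8-en-13-yn-7-one | O=C1C[C@H]2C(C)(C)CCC[C@]2(C)C(CCC#C[Si](C)(C)C)=C1C
F6 | step 9 | (7β)-14-(trimethylsilyl)-15,16-dinorlabd-8-en-13-yn-7-ol | O[C@H]1C[C@H]2C(C)(C)CCC[C@]2(C)C(CCC#C[Si](C)(C)C)=C1C
F7 | step 9 | N-[(7α)-14-(trimethylsilyl)-15,16-dinorlabd-8-en-13-yn-7-yl]-2-nitrobenzenesulfonohydrazide | NN([C@@H]1C[C@H]2C(C)(C)CCC[C@]2(C)C(CCC#C[Si](C)(C)C)=C1C)S(=O)(=O)c1ccccc1[N+](=O)[O-]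
F8 | step 9 | [(7α)-14-(trimethylsilyl)-15,16-dinorlabd-8-en-13-yn-7-yl]diazene | N=N[C@@H]1C[C@H]2C(C)(C)CCC[C@]2(C)C(CCC#C[Si](C)(C)C)=C1C
F9 | step 10 | (7α,8α)-7,8-epoxy-14-(trimethylsilyl)-15,16-dinorlabd-13-yne | O1[C@@H]2C[C@H]3C(C)(C)CCC[C@]3(C)[C@@H](CCC#C[Si](C)(C)C)[C@]12C
F10 | step 10 | (7α,8β)-14-(trimethylsilyl)-15,16-dinorlabd-13-yne-7,8-diol | O[C@@H]1C[C@H]2C(C)(C)CCC[C@]2(C)[C@@H](CCC#C[Si](C)(C)C)[C@@]1(C)O
F11 | step 10 | (8β)-8-hydroxy-14-(trimethylsilyl)-15,16-dinorlabd-13-yn-7-one | O=C1C[C@H]2C(C)(C)CCC[C@]2(C)[C@@H](CCC#C[Si](C)(C)C)[C@@]1(C)O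
F12 | step 10 | (7β,8β)-14-(trimethylsilyl)-15,16-dinorlabd-13-yne-7,8-diol | O[C@H]1C[C@H]2C(C)(C)CCC[C@]2(C)[C@@H](CCC#C[Si](C)(C)C)[C@@]1(C)O
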